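**Retrosynthetic overview**
1. Target 12 ← global O-demethylation of the macrocyclic dimethyl ether 11.
2. 11 ← closure of the 18-membered ring at the A–CH2CH2–B bridge by an intramolecular reductive Heck reaction of bromo-styrene 10 (proposed new step).
3. 10 ← C–CH2CH2–D bridge by hydroboration/B-alkyl Suzuki coupling of styrene 4 with aryl iodide 8.
4. 4 and 8 ← Wittig methylenation of diaryl ether aldehydes 3 (B–O–C, Chan–Lam) and 7 (D–O–A, SNAr).
5. Ring order: all four benzene rings are purchased; the only ring formed is the 18-membered macrocycle (step 6).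

Assumption: the target SMILES has no stereocentre and this marchantin-type ring has no configurationally stable axis or plane, so the compound is achiral and no enantiocontrol is needed.

**Route**

Step 1
Reactants: 1 isovanillin (3-hydroxy-4-methoxybenzaldehyde); 2 4-bromophenylboronic acid
Product: 3 3-(4-bromophenoxy)-4-methoxybenzaldehyde
Conditions: Cu(OAc)2 (0.5 equiv), pyridine (5 equiv), 4 Å MS, CH2Cl2, O2 (balloon), rt, 48 h
Reagents that add atoms: none
Why: Chan–Evans–Lam oxidative C–O coupling arylates the guaiacol-type phenol at room temperature with O2 as terminal oxidant, and leaves the aryl C–Br bond and the aldehyde untouched.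

Step 2
Reactants: 3 3-(4-bromophenoxy)-4-methoxybenzaldehyde
Product: 4 2-(4-bromophenoxy)-4-ethenyl-1-methoxybenzene
Conditions: Ph3PCH3Br (1.3 equiv), KOt-Bu (1.25 equiv), THF, 0 °C → rt
Reagents that add atoms: methyltriphenylphosphonium bromide, C[P+](c1ccccc1)(c1ccccc1)c1ccccc1.[Br-]
Why: Wittig methylenation with the non-stabilised ylide converts the aryl aldehyde cleanly into the styrene; the aryl bromide and diaryl ether are inert to the ylide.

Step 3
Reactants: 5 3-iodophenol; 6 2-fluoro-5-methoxybenzaldehyde
Product: 7 2-(3-iodophenoxy)-5-methoxybenzaldehyde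
Conditions: K2CO3 (1.5 equiv), DMA, 140 °C
Reagents that add atoms: none
Why: SNAr (addition–elimination through a Meisenheimer adduct): the ortho-formyl group activates the fluoride toward the phenoxide of 5, and the C–I bond is inert without a transition metal.

Step 4
Reactants: 7 2-(3-iodophenoxy)-5-methoxybenzaldehyde
Product: 8 2-ethenyl-1-(3-iodophenoxy)-4-methoxybenzene
Conditions: Ph3PCH3Br (1.3 equiv), KOt-Bu (1.25 equiv), THF, 0 °C → rt
Reagents that add atoms: methyltriphenylphosphonium bromide, C[P+](c1ccccc1)(c1ccccc1)c1ccccc1.[Br-]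
Why: Wittig methylenation; the base is consumed in forming the ylide before 7 is added, so the aryl iodide survives.

Step 5
Reactants: 4 2-(4-bromophenoxy)-4-ethenyl-1-methoxybenzene; 8 2-ethenyl-1-(3-iodophenoxy)-4-methoxybenzene
Product: 10 1-(3-{2-[3-(4-bromophenoxy)-4-methoxyphenyl]ethyl}phenoxy)-2-ethenyl-4-methoxybenzene, via B-{2-[3-(4-bromophenoxy)-4-methoxyphenyl]ethyl}-9-BBN 9 (not isolated)
Conditions: 4, 9-BBN (1.05 equiv), THF, 0 °C → rt, 4 h; then 3 M aq K3PO4 (3 equiv), 15 min; then 8 (1.1 equiv), PdCl2(dppf) (5 mol %), DMF, rt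
Reagents that add atoms: 9-BBN (9-borabicyclo[3.3.1]nonane), B1C2CCCC1CCC2 (its boron and carbon atoms are carried only in intermediate 9; product 10 keeps one hydrogen from it)
Why: anti-Markovnikov hydroboration of the styrene followed by B-alkyl Suzuki–Miyaura coupling; at room temperature Pd(dppf) inserts into the aryl iodide of 8 much faster than into the electron-rich aryl bromide, and the vinyl group of 8 is safe because residual B–H is destroyed by the aqueous base before 8 is added.

Step 6
Reactants: 10 1-(3-{2-[3-(4-bromophenoxy)-4-methoxyphenyl]ethyl}phenoxy)-2-ethenyl-4-methoxybenzene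
Product: 11 macrocyclic dimethyl ether (target with both phenols as OMe)
Conditions: Pd(P(t-Bu)3)2 (10 mol %), HCO2Na (3 equiv, suspended), 1,4-dioxane/DMA 9:1, 90 °C, 10 added by syringe pump over 12 h (final 2 mM)
Reagents that add atoms: none
Why: Proposed new method: a macrocyclising reductive Heck reaction (formal intramolecular anti-Markovnikov hydroarylation of a styrene), in which Pd(0)/P(t-Bu)3 adds oxidatively to the unhindered aryl bromide of ring B, 18-endo migratory insertion puts the aryl group on the terminal vinyl carbon to give an η3-benzyl-palladium species stabilised by the electron-rich ring A, and formate exchange, decarboxylation and C–H reductive elimination release the saturated CH2CH2 bridge without a strained ring stilbene, while the sparingly soluble formate and slow substrate addition keep direct ArPdBr reduction slower than ring closure; the closest known reaction types are the intermolecular Pd/formate reductive Heck hydroarylation of styrenes and the macrocyclising Mizoroki–Heck reaction, and to my knowledge a reductive Heck has not been used to close a macrocycle or to forge a bibenzyl cyclophane bridge.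

Step 7
Reactants: 11 macrocyclic dimethyl ether
Product: 12 target bis(bibenzyl) macrocycle CNP0135015.0
Conditions: BBr3 (6 equiv), CH2Cl2, −78 °C → rt; then H2O
Reagents that add atoms: none
Why: Lewis-acid aryl methyl ether cleavage (boron complexation, then bromide SN2 at the O-methyl carbon) frees both phenols, while the diaryl ethers and bibenzyl bridges are inert, and no stereocentre exists to be set or scrambled.

**Compound list**
1 | isovanillin (3-hydroxy-4-methoxybenzaldehyde) | COc1ccc(C=O)cc1O | starting material
2 | 4-bromophenylboronic acid | OB(O)c1ccc(Br)cc1 | starting material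
3 | 3-(4-bromophenoxy)-4-methoxybenzaldehyde | COc1ccc(C=O)cc1Oc1ccc(Br)cc1 | intermediate
4 | 2-(4-bromophenoxy)-4-ethenyl-1-methoxybenzene | COc1ccc(C=C)cc1Oc1ccc(Br)cc1 | intermediate
5 | 3-iodophenol | Oc1cccc(I)c1 | starting material
6 | 2-fluoro-5-methoxybenzaldehyde | COc1ccc(F)c(C=O)c1 | starting material
7 | 2-(3-iodophenoxy)-5-methoxybenzaldehyde | COc1ccc(Oc2cccc(I)c2)c(C=O)c1 | intermediate
8 | 2-ethenyl-1-(3-iodophenoxy)-4-methoxybenzene | COc1ccc(Oc2cccc(I)c2)c(C=C)c1 | intermediate
9 | B-{2-[3-(4-bromophenoxy)-4-methoxyphenyl]ethyl}-9-BBN (9-alkyl-9-borabicyclo[3.3.1]nonane) | COc1ccc(CCB2C3CCCC2CCC3)cc1Oc1ccc(Br)cc1 | intermediate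
10 | 1-(3-{2-[3-(4-bromophenoxy)-4-methoxyphenyl]ethyl}phenoxy)-2-ethenyl-4-methoxybenzene | COc1ccc(CCc2cccc(Oc3ccc(OC)cc3C=C)c2)cc1Oc1ccc(Br)cc1 | intermediate
11 | macrocyclic dimethyl ether of the target (18-membered bis(bibenzyl) bis(diaryl ether), both phenols as OMe) | COc1ccc2c(c1)CCc1ccc(cc1)Oc1cc(ccc1OC)CCc1cccc(c1)O2 | intermediate
12 | target bis(bibenzyl) macrocycle CNP0135015.0 (achiral) | Oc1ccc2c(c1)CCc1ccc(cc1)Oc1cc(ccc1O)CCc1cccc(c1)O2 | target

**Totals**
Total steps: 7. Longest linear sequence: 5 (steps 1, 2, 5, 6, 7; the branch 3, 4, 5, 6, 7 is equally long).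

**Three steps most likely to fail**

Step 6 (proposed new reductive Heck macrocyclisation). The main risks are hydrodebromination of 10 before ring closure and oligomerisation. The fallback uses known chemistry and sets out from 10. The vinyl group of 10 is hydroborated with 9-BBN (THF, rt) to give the B-alkyl-9-BBN adduct of 10 F1. F1 is then added by syringe pump to PdCl2(dppf)/AsPh3 and aqueous K3PO4 in THF/DMF at 60 °C (2 mM). At that temperature the aryl bromide couples, and the intramolecular B-alkyl Suzuki–Miyaura macrocyclisation gives the saturated bridge directly. The fallback comes back to the route at 11.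

Step 5 (one-pot hydroboration/Suzuki). The risks are coupling of the borane at the aryl bromide and hydroboration of the second styrene. The fallback sets out from 4 and 7, so no second vinyl group is present. A ligand-free Jeffery-type Heck reaction (Pd(OAc)2, Bu4NCl, NaHCO3, DMF, 60 °C) engages only the aryl iodide and gives 2-(3-{(E)-2-[3-(4-bromophenoxy)-4-methoxyphenyl]ethenyl}phenoxy)-5-methoxybenzaldehyde F2. Chemoselective alkene hydrogenation (H2 1 atm, Pd/C poisoned with Ph2S, EtOAc, rt) spares the C–Br bond and the aldehyde and gives 2-(3-{2-[3-(4-bromophenoxy)-4-methoxyphenyl]ethyl}phenoxy)-5-methoxybenzaldehyde F3. Wittig methylenation (Ph3PCH3Br, KOt-Bu, THF) then returns to the route at 10.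

Step 3 (SNAr on a fluoride deactivated by the para-methoxy group). The risk is low conversion or aldehyde decomposition at 140 °C. The fallback sets out from 5. A Chan–Lam coupling of 5 with commercial (2-formyl-4-methoxyphenyl)boronic acid, COc1ccc(B(O)O)c(C=O)c1 (Cu(OAc)2, pyridine, 4 Å MS, CH2Cl2, O2, rt), forms the same diaryl ether oxidatively and tolerates the aryl iodide. It comes back to the route at 7 and makes no new compound (F0).

**Further compounds**
F1 | step 6 | B-alkyl-9-BBN adduct of 10 (9-{2-[2-(3-{2-[3-(4-bromophenoxy)-4-methoxyphenyl]ethyl}phenoxy)-5-methoxyphenyl]ethyl}-9-borabicyclo[3.3.1]nonane) | COc1ccc(CCc2cccc(Oc3ccc(OC)cc3CCB3C4CCCC3CCC4)c2)cc1Oc1ccc(Br)cc1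
F2 | step 5 | 2-(3-{(E)-2-[3-(4-bromophenoxy)-4-methoxyphenyl]ethenyl}phenoxy)-5-methoxybenzaldehyde | COc1ccc(/C=C/c2cccc(Oc3ccc(OC)cc3C=O)c2)cc1Oc1ccc(Br)cc1
F3 | step 5 | 2-(3-{2-[3-(4-bromophenoxy)-4-methoxyphenyl]ethyl}phenoxy)-5-methoxybenzaldehyde | COc1ccc(CCc2cccc(Oc3ccc(OC)cc3C=O)c2)cc1Oc1ccc(Br)cc1
F0 | step 3 | none | none
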